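The route rests on one disconnection: the O–C2 bond of the left oxepane (squalene numbering; ring atoms O, C2, C3, C4, C5, C6, C7). The vicinal pair C2 (gem-dimethyl ether carbon) and C3 (free carbinol) is read as a latent trisubstituted epoxide. In the final step the C7 hydroxyl of the left cyclohexane (C6–C11) opens that epoxide at tertiary C2 in a 7-endo mode, which closes the oxepane and unveils the only free hydroxyl of the target in a single isomerization. The precursor is a tricyclic epoxy alcohol that already carries the diacetylated right oxepane–cyclohexane and the left methylenecyclohexanol.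

Key step: step 16

Numbering used throughout: left oxepane O, C2 (CMe2), C3 (CHOH), C4, C5, C6 (C–Me), C7 (CH–O); left cyclohexane C6–C11 (C10 carries the exocyclic CH2, C26); linker C12–C13; right cyclohexane C14–C19 (C15 carries Me and OAc); right oxepane O, C18, C19, C20, C21, C22 (CHOAc), C23 (CMe2).

Assumption: geranylacetone is used as the isomerically pure (5E) compound. The D-fructose-derived Shi ketone is taken to give the (R)-configured epoxides on these E-trisubstituted and prenyl-type alkenes, and D-(−)-tartrate the (2R,3R)-epoxy alcohol from geraniol; this is the sense the given enantiomer requires.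

Step 1
Reactants: 1 (E)-geranylacetone
Product: 2 all-(R) diepoxy ketone
Conditions: D-fructose-derived Shi ketone (0.6 equiv), Oxone (2KHSO5·KHSO4·K2SO4), K2CO3, Bu4NHSO4, Na2B4O7 buffer (pH 10.5), MeCN–CH2(OMe)2–H2O, 0 °C
Reagents that add atoms: potassium peroxymonosulfate (KHSO5, active component of Oxone), [K+].OOS(=O)(=O)[O-]
Why: Shi epoxidation (chiral dioxirane, spiro transition state) attacks only the two electron-rich trisubstituted alkenes and, under reagent control, sets C18, C19 and C22 as the (R,R,R)-diepoxide while the ketone stays untouched.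

Step 2
Reactants: 2 all-(R) diepoxy ketone
Product: 6 diepoxy vinyl ketone, via lithium enolate 3 (not isolated), via Mannich base 4 (not isolated), via methiodide 5 (not isolated)
Conditions: LiN(iPr)2, THF, −78 °C; Me2N=CH2+ I− (Eschenmoser's salt), −78 → 23 °C; MeI, CH2Cl2, 23 °C; aq. NaHCO3, 23 °C
Reagents that add atoms: Eschenmoser's salt (N,N-dimethylmethyleneiminium iodide), C=[N+](C)C.[I-]
Why: Kinetic deprotonation of the methyl ketone on the methyl side, Mannich reaction with Eschenmoser's salt and Hofmann-type elimination of the quaternized amine should give the vinyl ketone regioselectively, and the trisubstituted epoxides tolerate these cold, weakly nucleophilic conditions.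

Step 3
Reactants: 6 diepoxy vinyl ketone
Product: 7 (Z)-trimethylsilyl enol ether
Conditions: CH2=CHMgBr, CuBr·SMe2 (10 mol %), Me3SiCl, THF, −78 °C; Et3N, cold aq. NaHCO3 work-up
Reagents that add atoms: vinylmagnesium bromide, C=C[Mg]Br; chlorotrimethylsilane, C[Si](C)(C)Cl
Why: Copper-catalysed conjugate addition of the vinyl Grignard reagent to the s-cis enone with in-situ O-silylation should give the regiodefined, predominantly (Z)-configured silyl enol ether that marks C14 as the nucleophilic carbon, and trisubstituted epoxides are inert to cuprates at −78 °C.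

Step 4
Reactants: 7 (Z)-trimethylsilyl enol ether
Product: 8 bicyclic silyloxy ketone
Conditions: Me3SiOTf (0.5 equiv), 2,6-di-tert-butyl-4-methylpyridine, CH2Cl2, −78 °C
Reagents that add atoms: none
Why: Tandem oxa-/carbacyclization (epoxide-opening cascade of the cation–olefin type): silylation of the terminal epoxide makes tertiary C23 electrophilic, the C18–C19 epoxide oxygen attacks it to give a bicyclic epoxonium ion, and enol ether carbon C14 opens this ion at tertiary C19 anti to oxygen through a chair transition state, so that C22 and C18 are retained, C19 is inverted (trans ring fusion) and C14 carries its chain equatorially (any C14 epimer from the minor enol ether isomer is expected to converge on this more stable isomer with DBU), while the silyl group of the enol ether regenerates the promoter.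

Step 5
Reactants: 8 bicyclic silyloxy ketone
Product: 9 bicyclic tertiary alcohol
Conditions: MeMgBr, CeCl3, THF, −78 → 0 °C; aq. NH4Cl
Reagents that add atoms: methylmagnesium bromide, C[Mg]Br
Why: Organocerium 1,2-addition to the hindered ketone without enolization, the nucleophile entering equatorially because the axial C19 methyl blocks the axial trajectory, which should set C15 with the hydroxyl axial and cis to that methyl.

Step 6
Reactants: 9 bicyclic tertiary alcohol
Product: 10 bicyclic allyl diacetate
Conditions: Ac2O, Sc(OTf)3 (5 mol %), MeCN, −20 °C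
Reagents that add atoms: acetic anhydride, CC(=O)OC(C)=O
Why: Sc(OTf)3-catalysed acylation with acetic anhydride is strong enough for the hindered axial tertiary alcohol and converts the trimethylsilyl ether directly into the C22 acetate, no stereocenter being touched.

Step 7
Reactants: 10 bicyclic allyl diacetate
Product: 12 diacetoxy aldehyde, via ozonide 11 (not isolated)
Conditions: O3, CH2Cl2, −78 °C; PPh3, −78 → 23 °C
Reagents that add atoms: ozone, [O-][O+]=O
Why: Ozonolysis with reductive work-up cleaves the only alkene of 10 and leaves C12 as the aldehyde without touching the β-stereocenter C14.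

Step 8
Reactants: 13 geraniol
Product: 14 (2R,3R)-epoxygeraniol
Conditions: t-BuOOH, Ti(OiPr)4 (5 mol %), D-(−)-diisopropyl tartrate (7 mol %), 4 Å molecular sieves, CH2Cl2, −20 °C
Reagents that add atoms: tert-butyl hydroperoxide, CC(C)(C)OO
Why: Sharpless asymmetric epoxidation epoxidizes only the allylic alkene, and the D-tartrate ligand delivers oxygen to the face that gives the (2R,3R)-epoxide, the future C7 and C6.

Step 9
Reactants: 14 (2R,3R)-epoxygeraniol
Product: 15 epoxy iodide
Conditions: PPh3, I2, imidazole, Et2O–MeCN, 0 °C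
Reagents that add atoms: iodine, II
Why: Appel-type iodination converts the primary alcohol into the iodide by SN2 at the CH2 group, the adjacent epoxide and its two stereocenters staying intact.

Step 10
Reactants: 15 epoxy iodide; 16 dimethyl (2-oxopropyl)phosphonate
Product: 18 epoxy β-ketophosphonate, via phosphonate dianion 17 (not isolated)
Conditions: 16, NaH then n-BuLi, THF, 0 °C; 15, −78 → 0 °C; aq. NH4Cl
Reagents that add atoms: none
Why: Alkylation of the β-ketophosphonate 1,3-dianion occurs at the more basic terminal carbanion by SN2 at the primary iodide, which joins C9 to C8 and leaves the epoxide untouched.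

Step 11
Reactants: 12 diacetoxy aldehyde; 18 epoxy β-ketophosphonate
Product: 19 (E)-enone
Conditions: LiCl, iPr2NEt, MeCN, 23 °C
Reagents that add atoms: none
Why: Horner–Wadsworth–Emmons olefination under Masamune–Roush conditions should join the two halves as the (E)-enone under conditions mild enough for the acetates, the epoxide and the aldehyde α-methylene.

Step 12
Reactants: 19 (E)-enone
Product: 20 (Z)-triethylsilyl enol ether
Conditions: Et3SiH, RhCl(PPh3)3 (2 mol %), THF, 50 °C
Reagents that add atoms: triethylsilane, CC[SiH](CC)CC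
Why: Rhodium-catalysed 1,4-hydrosilylation of the enone should give the silyl enol ether regiospecifically toward C11 and mainly as the (Z)-isomer, the trisubstituted alkene, epoxide and esters being inert.

Step 13
Reactants: 20 (Z)-triethylsilyl enol ether
Product: 21 tricyclic hydroxy ketone
Conditions: MeAlCl2 (3 equiv), CH2Cl2, −78 °C; aq. NaHCO3
Reagents that add atoms: none
Why: Lewis-acid-promoted epoxide-opening carbocyclization (cation–olefin cyclization with a silyl enol ether terminator): C11 attacks the activated epoxide at tertiary C6 anti to oxygen through a chair transition state, so that C7 is retained, C6 is inverted and the C11 chain is equatorial (also the preferred α-epimer of the ketone), the prenyl alkene being unable to reach C6 in a favourable ring size.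

Step 14
Reactants: 21 tricyclic hydroxy ketone
Product: 22 tricyclic methylene alcohol
Conditions: Zn, CH2Br2, TiCl4 (reagent pre-formed in THF), CH2Cl2, 0 → 23 °C
Reagents that add atoms: dibromomethane, BrCBr
Why: Takai–Lombardo methylenation is non-basic and selective for the ketone over the acetates, so the exocyclic alkene should be installed without epimerizing C11.

Step 15
Reactants: 22 tricyclic methylene alcohol
Product: 23 tricyclic epoxy alcohol
Conditions: D-fructose-derived Shi ketone (0.3 equiv), Oxone (2KHSO5·KHSO4·K2SO4, 1.3 equiv KHSO5), K2CO3, Bu4NHSO4, Na2B4O7 buffer (pH 10.5), MeCN–CH2(OMe)2–H2O, 0 °C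
Reagents that add atoms: potassium peroxymonosulfate (KHSO5, active component of Oxone), [K+].OOS(=O)(=O)[O-]
Why: Shi epoxidation is much faster on the electron-rich trisubstituted alkene than on the hindered 1,1-disubstituted exocyclic alkene, and reagent control should set C3 as (R).

Step 16
Reactants: 23 tricyclic epoxy alcohol
Product: 24 target CNP0412606.2
Conditions: BF3·OEt2 (0.2 equiv), CH2Cl2, −78 → −40 °C; Et3N
Reagents that add atoms: none
Why: BF3 coordinates the epoxide oxygen and the C2–O bond lengthens toward the tertiary, gem-dimethyl-stabilized carbon; the equatorial C7 hydroxyl, held gauche to the equatorial C5–C4 chain on the rigid chair, attacks C2 with loss of a proton, an acid-promoted endo-selective epoxy-alcohol cyclization of the kind used for fused oxepanes from trisubstituted epoxides that carry the extra alkyl groups on the distal carbon. The oxepane is closed in the 7-endo-tet mode and is trans-fused to the cyclohexane because both ring bonds at C6 and C7 are equatorial. No new stereocenter arises at C2 (two methyl groups), and C3 keeps the (R) configuration installed in step 15 because only the C2–O bond breaks, so the free hydroxyl of the target appears with retention. The step needs regioselectivity for tertiary C2 over secondary C3 (6-exo), which the cation-stabilizing gem-dimethyl carbon and the low-temperature Lewis-acid conditions should secure, and chemoselectivity over the acetates and the exocyclic alkene, which are not expected to react with catalytic BF3·OEt2 at this temperature.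

Compound list

1 | (5E)-6,10-dimethylundeca-5,9-dien-2-one, (E)-geranylacetone | CC(=O)CC/C=C(\C)CCC=C(C)C | starting material
2 | 4-[(2R,3R)-3-{2-[(2R)-3,3-dimethyloxiran-2-yl]ethyl}-3-methyloxiran-2-yl]butan-2-one, all-(R) diepoxy ketone | CC(=O)CC[C@H]1O[C@]1(C)CC[C@H]1OC1(C)C | intermediate
3 | lithium enolate of 2 on the methyl side | [Li+].C=C([O-])CC[C@H]1O[C@]1(C)CC[C@H]1OC1(C)C | intermediate (not isolated)
4 | Mannich base, 1-(dimethylamino)pentan-3-one carrying the diepoxide chain of 2 at C5 | CN(C)CCC(=O)CC[C@H]1O[C@]1(C)CC[C@H]1OC1(C)C | intermediate (not isolated)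
5 | methiodide of 4, trimethylammonium iodide | C[N+](C)(C)CCC(=O)CC[C@H]1O[C@]1(C)CC[C@H]1OC1(C)C.[I-] | intermediate (not isolated)
6 | 5-[(2R,3R)-3-{2-[(2R)-3,3-dimethyloxiran-2-yl]ethyl}-3-methyloxiran-2-yl]pent-1-en-3-one, diepoxy vinyl ketone | C=CC(=O)CC[C@H]1O[C@]1(C)CC[C@H]1OC1(C)C | intermediate
7 | (3Z)-3-(trimethylsilyloxy)hepta-3,6-diene carrying the diepoxide unit of 2 at C1, (Z)-trimethylsilyl enol ether | C=CC/C=C(\O[Si](C)(C)C)CC[C@H]1O[C@]1(C)CC[C@H]1OC1(C)C | intermediate
8 | trans-fused (3R,5aR,6R,9aR)-6-allyl-2,2,5a-trimethyl-3-(trimethylsilyloxy)perhydro-1-benzoxepin-7-one, bicyclic silyloxy ketone | C=CC[C@@H]1[C@@]2(C)CC[C@@H](O[Si](C)(C)C)C(C)(C)O[C@@H]2CCC1=O | intermediate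
9 | (3R,5aR,6R,7S,9aR)-6-allyl-2,2,5a,7-tetramethyl-3-(trimethylsilyloxy)perhydro-1-benzoxepin-7-ol (7-OH axial, cis to the 5a-methyl), bicyclic tertiary alcohol | C=CC[C@@H]1[C@@]2(C)CC[C@@H](O[Si](C)(C)C)C(C)(C)O[C@@H]2CC[C@]1(C)O | intermediate
10 | (3R,5aR,6R,7S,9aR)-6-allyl-2,2,5a,7-tetramethylperhydro-1-benzoxepine-3,7-diyl diacetate, bicyclic allyl diacetate | C=CC[C@@H]1[C@@]2(C)CC[C@@H](OC(C)=O)C(C)(C)O[C@@H]2CC[C@]1(C)OC(C)=O | intermediate
11 | ozonide (1,2,4-trioxolane) of the allyl group of 10 | C1(C[C@@H]2[C@@]3(C)CC[C@@H](OC(C)=O)C(C)(C)O[C@@H]3CC[C@]2(C)OC(C)=O)OCOO1 | intermediate (not isolated)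
12 | 2-[(3R,5aR,6R,7S,9aR)-3,7-diacetoxy-2,2,5a,7-tetramethylperhydro-1-benzoxepin-6-yl]acetaldehyde, diacetoxy aldehyde | O=CC[C@@H]1[C@@]2(C)CC[C@@H](OC(C)=O)C(C)(C)O[C@@H]2CC[C@]1(C)OC(C)=O | intermediate
13 | geraniol, (2E)-3,7-dimethylocta-2,6-dien-1-ol | CC(C)=CCC/C(C)=C/CO | starting material
14 | (2R,3R)-2,3-epoxygeraniol, [(2R,3R)-3-methyl-3-(4-methylpent-3-en-1-yl)oxiran-2-yl]methanol | OC[C@H]1O[C@]1(C)CCC=C(C)C | intermediate
15 | (2S,3R)-2-(iodomethyl)-3-methyl-3-(4-methylpent-3-en-1-yl)oxirane, epoxy iodide (same spatial arrangement as 14) | IC[C@H]1O[C@]1(C)CCC=C(C)C | intermediate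
16 | dimethyl (2-oxopropyl)phosphonate | COP(=O)(OC)CC(C)=O | starting material
17 | 1,3-dianion of 16 (sodium lithium salt), phosphonate dianion | [Na+].[Li+].COP(=O)(OC)[CH-]C(=O)[CH2-] | intermediate (not isolated)
18 | dimethyl {4-[(2R,3R)-3-methyl-3-(4-methylpent-3-en-1-yl)oxiran-2-yl]-2-oxobutyl}phosphonate, epoxy β-ketophosphonate | COP(=O)(OC)CC(=O)CC[C@H]1O[C@]1(C)CCC=C(C)C | intermediate
19 | (E)-enone C10(=O)–C11=C12 joining the right bicycle of 12 (through C13) to the left epoxy chain of 18 | O=C(/C=C/C[C@@H]1[C@@]2(C)CC[C@@H](OC(C)=O)C(C)(C)O[C@@H]2CC[C@]1(C)OC(C)=O)CC[C@H]1O[C@]1(C)CCC=C(C)C | intermediate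
20 | (Z)-triethylsilyl enol ether of 19 (C10–OSiEt3, C10=C11, silyloxy cis to C12) | CC[Si](CC)(CC)O/C(CC[C@H]1O[C@]1(C)CCC=C(C)C)=C\CC[C@@H]1[C@@]2(C)CC[C@@H](OC(C)=O)C(C)(C)O[C@@H]2CC[C@]1(C)OC(C)=O | intermediate
21 | (2R,3R,4R)-4-hydroxy-3-methyl-3-(4-methylpent-3-en-1-yl)cyclohexan-1-one carrying at C2 the 2-[(3R,5aR,6R,7S,9aR)-3,7-diacetoxy-2,2,5a,7-tetramethylperhydro-1-benzoxepin-6-yl]ethyl group, tricyclic hydroxy ketone | O=C1CC[C@@H](O)[C@](C)(CCC=C(C)C)[C@H]1CC[C@@H]1[C@@]2(C)CC[C@@H](OC(C)=O)C(C)(C)O[C@@H]2CC[C@]1(C)OC(C)=O | intermediate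
22 | (1R,2R,3S)-2-methyl-4-methylidene-2-(4-methylpent-3-en-1-yl)cyclohexan-1-ol carrying the same bicyclic ethyl group at C3, tricyclic methylene alcohol | C=C1CC[C@@H](O)[C@](C)(CCC=C(C)C)[C@H]1CC[C@@H]1[C@@]2(C)CC[C@@H](OC(C)=O)C(C)(C)O[C@@H]2CC[C@]1(C)OC(C)=O | intermediate
23 | (2R)-3,3-dimethyloxirane derived from the prenyl alkene of 22, tricyclic epoxy alcohol | C=C1CC[C@@H](O)[C@](C)(CC[C@H]2OC2(C)C)[C@H]1CC[C@@H]1[C@@]2(C)CC[C@@H](OC(C)=O)C(C)(C)O[C@@H]2CC[C@]1(C)OC(C)=O | intermediate
24 | CNP0412606.2, (3R,6R,7R,11S,14R,15S,18R,19R,22R) in the numbering above | C=C1CC[C@H]2OC(C)(C)[C@H](O)CC[C@]2(C)[C@H]1CC[C@@H]1[C@@]2(C)CC[C@@H](OC(C)=O)C(C)(C)O[C@@H]2CC[C@]1(C)OC(C)=O | target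

Total step count: 16. Longest linear sequence: 13 steps (steps 1–7 and 11–16, from geranylacetone); the left-half branch (steps 8–10) adds 3 steps.

Steps most likely to fail

1. Step 16 (key step). The process at risk is regiochemical leakage: attack of the C7 oxygen at secondary C3 (6-exo), or hydride shift or elimination of the activated epoxide before the slow seven-membered closure. Fallback: from 23, Cp2TiCl (generated from Cp2TiCl2 and Mn) isomerizes the epoxide to the 2-methylallyl alcohol F1 with C3 retained. Iodoetherification with N-iodosuccinimide can then only deliver the C7 oxygen to the tertiary alkene carbon C2 (7-endo; the other alkene carbon would need an eight-membered ring, and the C3 hydroxyl could only form a three-membered ring), giving the iodomethyl oxepane F2. Bu3SnH with AIBN removes the iodine and restores the gem-dimethyl group, arriving at 24.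

2. Step 4. The tandem process may stall after epoxonium formation, because the trisubstituted enol ether carbon must bond to a fully substituted centre, and an E/Z mixture of enol ethers would erode control at C14. Fallback: stepwise ring formation with the chemistry used on the left half. It sets out from 18: Horner–Wadsworth–Emmons reaction with aqueous formaldehyde (K2CO3) gives the monoepoxy vinyl ketone F3. Vinyl cuprate addition and silylation as in step 3 give the silyl enol ether F4. MeAlCl2 monocyclization as in step 13 gives the monocyclic hydroxy ketone F5. Shi epoxidation of its prenyl alkene (the allyl group is inert) gives the epoxy alcohol F6, and BF3·OEt2 closes the oxepane to the bicyclic hydroxy ketone F7. Me3SiCl with imidazole returns 8.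

3. Step 13. The silyl enol ether may be too weak or too hindered a terminator, so that the activated epoxide rearranges by hydride shift or the enol ether is lost by protodesilylation before C–C bond formation. Fallback: from 19, conjugate reduction with LiBH(s-Bu)3 and trapping of the (Z)-enolate with PhNTf2 gives the enol triflate F8. Pd(PPh3)4-catalysed Negishi coupling with Me3SiCH2ZnCl gives the allylsilane F9. MeAlCl2-promoted epoxide–allylsilane cyclization then forms the cyclohexane and the exocyclic methylene together, arriving at 22 and replacing steps 13 and 14.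

Further compounds

F1 | step 16 | 2-methylallyl alcohol (C3–OH retained, C2=CH2) from 23 | C=C1CC[C@@H](O)[C@](C)(CC[C@@H](O)C(C)=C)[C@H]1CC[C@@H]1[C@@]2(C)CC[C@@H](OC(C)=O)C(C)(C)O[C@@H]2CC[C@]1(C)OC(C)=O
F2 | step 16 | iodomethyl oxepane (C2 epimers) | C=C1CC[C@H]2OC(C)(CI)[C@H](O)CC[C@]2(C)[C@H]1CC[C@@H]1[C@@]2(C)CC[C@@H](OC(C)=O)C(C)(C)O[C@@H]2CC[C@]1(C)OC(C)=O
F3 | step 4 | monoepoxy vinyl ketone | C=CC(=O)CC[C@H]1O[C@]1(C)CCC=C(C)C
F4 | step 4 | (Z)-trimethylsilyl enol ether of the monoepoxide series | C=CC/C=C(\O[Si](C)(C)C)CC[C@H]1O[C@]1(C)CCC=C(C)C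
F5 | step 4 | (2R,3R,4R)-2-allyl-4-hydroxy-3-methyl-3-(4-methylpent-3-en-1-yl)cyclohexan-1-one | O=C1CC[C@@H](O)[C@](C)(CCC=C(C)C)[C@H]1CC=C
F6 | step 4 | epoxy alcohol from the prenyl alkene of F5 | O=C1CC[C@@H](O)[C@](C)(CC[C@H]2OC2(C)C)[C@H]1CC=C
F7 | step 4 | bicyclic hydroxy ketone (desilyl 8) | C=CC[C@@H]1[C@@]2(C)CC[C@@H](O)C(C)(C)O[C@@H]2CCC1=O
F8 | step 13 | (Z)-enol triflate from 19 | O=S(=O)(O/C(CC[C@H]1O[C@]1(C)CCC=C(C)C)=C\CC[C@@H]1[C@@]2(C)CC[C@@H](OC(C)=O)C(C)(C)O[C@@H]2CC[C@]1(C)OC(C)=O)C(F)(F)F
F9 | step 13 | (Z)-allylsilane (C10–CH2SiMe3, C10=C11) | C[Si](C)(C)C/C(CC[C@H]1O[C@]1(C)CCC=C(C)C)=C\CC[C@@H]1[C@@]2(C)CC[C@@H](OC(C)=O)C(C)(C)O[C@@H]2CC[C@]1(C)OC(C)=O
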